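**Retrosynthetic overview**
1. The strategy rests on the C3–C4 bond of the pyrrolidin-2-one ring (ring B: N1, C2=O, C3, C4, C5). C2–C3 is an acyl-derived pair and C4–C5 an N-alkyl-derived pair, so ring B opens to an acryloyl and an allyl group on the same benzylic nitrogen.
2. Target 11 ⇒ dimethyl ether 9 (O-demethylation last) ⇒ unsaturated lactam 8 (saturation of C3=C4) ⇒ diene 7 (ring-closing metathesis).
3. 7 ⇒ acryloyl chloride 6 + secondary amine 5 ⇒ allylamine 4 + benzyl bromide 3 ⇒ 3,4-dimethoxytoluene 1 (ring tribromination, then benzylic bromination).
4. Ring order: the benzene ring (ring A) is bought and fully substituted first. Ring B is the only ring formed, in step 5.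

Key step: step 5

Remark: the target is achiral, with no stereocentre and no stereogenic double bond, so the SMILES strings carry no stereo descriptors.

**Step 1**
Reactants: 1 3,4-dimethoxytoluene
Product: 2 2,3,6-tribromo-4,5-dimethoxytoluene
Conditions: Br2 (4.5 equiv), FeBr3 (5 mol %), CH2Cl2, 0 °C to reflux, dark
Reagents that add atoms: bromine, BrBr
Why: Exhaustive electrophilic aromatic bromination: each of the three free ring positions is ortho or para to a methoxy or methyl donor, so excess Br2 with a Lewis acid should fill all of them, and no regiochemical choice remains once the ring is hexasubstituted.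

**Step 2**
Reactants: 2 2,3,6-tribromo-4,5-dimethoxytoluene
Product: 3 2,3,6-tribromo-4,5-dimethoxybenzyl bromide
Conditions: NBS (1.1 equiv), AIBN (5 mol %), PhCF3, 85 °C
Reagents that add atoms: N-bromosuccinimide, O=C1CCC(=O)N1Br
Why: Wohl–Ziegler radical bromination: the methyl group holds the weakest C–H bonds, the ring has no free position for ionic bromination, and the two flanking ortho bromines slow a second hydrogen abstraction, which should hold the reaction at the monobromide.

**Step 3**
Reactants: 3 2,3,6-tribromo-4,5-dimethoxybenzyl bromide; 4 allylamine
Product: 5 N-(2,3,6-tribromo-4,5-dimethoxybenzyl)prop-2-en-1-amine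
Conditions: allylamine (6 equiv), K2CO3 (1.5 equiv), MeCN, 0 °C to rt
Reagents that add atoms: none
Why: SN2 N-alkylation of a primary amine by a benzylic bromide: the large excess of the volatile amine and the crowding by the two ortho bromines should suppress a second alkylation, and aryl bromides do not react with amines in the absence of a metal catalyst.

**Step 4**
Reactants: 5 N-(2,3,6-tribromo-4,5-dimethoxybenzyl)prop-2-en-1-amine; 6 acryloyl chloride
Product: 7 N-allyl-N-(2,3,6-tribromo-4,5-dimethoxybenzyl)acrylamide
Conditions: acryloyl chloride (1.3 equiv), 2 M aq. NaOH, CH2Cl2, 0 °C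
Reagents that add atoms: none
Why: Schotten–Baumann N-acylation: at 0 °C the secondary amine attacks the acid chloride carbonyl far faster than it adds in a conjugate sense, and the aqueous base takes up the HCl.

**Step 5**
Reactants: 7 N-allyl-N-(2,3,6-tribromo-4,5-dimethoxybenzyl)acrylamide
Product: 8 1-(2,3,6-tribromo-4,5-dimethoxybenzyl)-1,5-dihydro-2H-pyrrol-2-one
Conditions: second-generation Grubbs catalyst RuCl2(=CHPh)(PCy3)(SIMes) (5 mol %; SIMes = 1,3-dimesitylimidazolidin-2-ylidene), CH2Cl2 (0.02 M), reflux, argon sweep
Reagents that add atoms: none
Why: Ring-closing olefin metathesis by the Chauvin mechanism: the ruthenium benzylidene first exchanges with the more electron-rich allyl C=C, the resulting alkylidene at the future C4 adds [2+2] across the acrylamide C=C, and cycloreversion of the ruthenacyclobutane delivers the C3=C4 bond and Ru=CH2, which carries the chain while ethylene leaves as a gas. The closest known reaction type is the ring closure of N-benzyl-N-allylacrylamides to 1,5-dihydropyrrol-2-ones with ruthenium catalysts that bear an N-heterocyclic carbene, which are active enough for the electron-poor acyl-side alkene. The five-membered ring N1–C2–C3=C4–C5 is closed by an intramolecular alkylidene/alkene metathesis in which both terminal CH2 groups are lost, so the new alkene is endocyclic and can only be cis. No stereocentre is formed. The selectivity needed is ring closure over intermolecular cross-metathesis, and it is secured by the tertiary amide, whose rotamers interconvert at reflux and feed the one that holds the allyl group next to the vinyl group, by the reluctance of acrylamides to homodimerise, and by working at about 0.02 M. The aryl C–Br bonds, the methyl ethers and the fully substituted ring A offer no alkene, no free N–H and no chelating donor, so they should pass through untouched.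

**Step 6**
Reactants: 8 1-(2,3,6-tribromo-4,5-dimethoxybenzyl)-1,5-dihydro-2H-pyrrol-2-one
Product: 9 1-(2,3,6-tribromo-4,5-dimethoxybenzyl)pyrrolidin-2-one
Conditions: H2 (3 bar), RhCl(PPh3)3 (5 mol %), toluene–EtOH 1:1, 40 °C
Reagents that add atoms: none
Why: Homogeneous hydrogenation with Wilkinson's catalyst: the dihydride formed from monovalent rhodium binds the unhindered cis-disubstituted C3=C4 alkene and transfers both hydrogens to it, while under these mild conditions it neither inserts into aryl C–Br bonds nor cleaves the benzylic C–N bond, as a heterogeneous palladium catalyst would, and no stereocentre arises.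

**Step 7**
Reactants: 9 1-(2,3,6-tribromo-4,5-dimethoxybenzyl)pyrrolidin-2-one
Product: 11 1-(2,3,6-tribromo-4,5-dihydroxybenzyl)pyrrolidin-2-one, via cyclic bromoborate 10 (not isolated)
Conditions: BBr3 (4 equiv), CH2Cl2, −78 °C to rt; then ice-water, 0 °C
Reagents that add atoms: none
Why: Lewis-acid cleavage of aryl methyl ethers: BBr3 binds each ether oxygen and bromide removes the methyl group by SN2, the extra equivalents cover the Lewis-basic lactam carbonyl, and the cold aqueous quench hydrolyses the borate without solvolysis of the para-hydroxybenzylic C–N bond.

**Compound list**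
1 | 3,4-dimethoxytoluene | Cc1ccc(OC)c(OC)c1 | starting material
2 | 2,3,6-tribromo-4,5-dimethoxytoluene | Cc1c(Br)c(OC)c(OC)c(Br)c1Br | intermediate
3 | 2,3,6-tribromo-4,5-dimethoxybenzyl bromide | BrCc1c(Br)c(OC)c(OC)c(Br)c1Br | intermediate
4 | allylamine (prop-2-en-1-amine) | C=CCN | starting material
5 | N-(2,3,6-tribromo-4,5-dimethoxybenzyl)prop-2-en-1-amine | C=CCNCc1c(Br)c(OC)c(OC)c(Br)c1Br | intermediate
6 | acryloyl chloride | C=CC(=O)Cl | starting material
7 | N-allyl-N-(2,3,6-tribromo-4,5-dimethoxybenzyl)acrylamide | C=CCN(Cc1c(Br)c(OC)c(OC)c(Br)c1Br)C(=O)C=C | intermediate
8 | 1-(2,3,6-tribromo-4,5-dimethoxybenzyl)-1,5-dihydro-2H-pyrrol-2-one | O=C1C=CCN1Cc1c(Br)c(OC)c(OC)c(Br)c1Br | intermediate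
9 | 1-(2,3,6-tribromo-4,5-dimethoxybenzyl)pyrrolidin-2-one | O=C1CCCN1Cc1c(Br)c(OC)c(OC)c(Br)c1Br | intermediate
10 | 1-[(2,4,6,7-tetrabromo-1,3,2-benzodioxaborol-5-yl)methyl]pyrrolidin-2-one (cyclic bromoborate, not isolated) | O=C1CCCN1Cc1c(Br)c2OB(Br)Oc2c(Br)c1Br | intermediate
11 | 1-(2,3,6-tribromo-4,5-dihydroxybenzyl)pyrrolidin-2-one | O=C1CCCN1Cc1c(Br)c(O)c(O)c(Br)c1Br | target

**Total step count:** 7
**Longest linear sequence:** 7 (1 → 11)

**Steps most likely to fail**

Step 5 (ring-closing metathesis).
- Risk: the alkylidene loaded on the allyl arm may be held back by chelation to the amide carbonyl, or may decay before it adds to the electron-poor acrylamide alkene. Intermolecular coupling through the allyl groups would then overtake ring closure.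
- Fallback: olefin metathesis is given up and the intact lactam ring is attached instead. Setting out from benzyl bromide 3, commercial pyrrolidin-2-one (O=C1CCCN1) is deprotonated with NaH in DMF at 0 °C and N-alkylated by 3 in an SN2 reaction at rt. This bypasses 5, 7 and 8 and comes back to the route at 9, ahead of step 7. No compound outside the list is made (F0).

Step 1 (exhaustive bromination).
- Risk: the reaction may stall after the second bromine, because the last free position lies between the methyl and a methoxy group on a ring that is already deactivated. Forcing it may start cleavage of the methyl ethers by HBr and the Lewis acid.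
- Fallback: bromination is carried out at the free catechol stage, where the ring is far more activated and no Lewis acid is needed. Setting out from 1, both ethers are cleaved with BBr3 in CH2Cl2 to 4-methylbenzene-1,2-diol F1. This compound is also an article of commerce, so the operation can be skipped. Br2 (3.3 equiv) in AcOH–CHCl3 at rt should then fill all three free positions to give 3,4,6-tribromo-5-methylbenzene-1,2-diol F2. Double O-methylation with dimethyl sulfate and K2CO3 in refluxing acetone comes back to the route at 2.

Step 6 (chemoselective hydrogenation).
- Risk: turnover on the conjugated, electron-poor alkene may be slow, with double-bond migration. Under forcing pressure or temperature, hydrogenolysis of C–Br bonds may set in.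
- Fallback: hydrogen is transferred without any metal. Setting out from 8, diimide is generated in the flask from 2-nitrobenzenesulfonyl hydrazide and Et3N in CH2Cl2 at rt, in excess and added in portions. It should deliver both hydrogens to C3=C4 in a concerted syn transfer that cannot touch aryl halides. This comes back to the route at 9. No compound outside the list is made (F0).

**Further compounds**
F0 | step 5 | none | none
F1 | step 1 | 4-methylbenzene-1,2-diol | Cc1ccc(O)c(O)c1
F2 | step 1 | 3,4,6-tribromo-5-methylbenzene-1,2-diol | Cc1c(Br)c(O)c(O)c(Br)c1Br
F0 | step 6 | none | none
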